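1.00 decade of time lies between the first south-west reading, at 1.50 min, where Qf already stands at its later level, and the 15 min each new flask gets, so treat the new flasks as end states.

| flask | Qa | Qb | remark | time |
|---|---|---|---|---|
| south-west | 2 mM | 1.3 mM | run made earlier |  |
| south-east | 2 mM | 7.6 mM | run made earlier |  |
| Thursday's | 2.0 mM | 1.00 mM |  | 15 min |
| Monday's | 2.0 mM | 1.60 mM |  | 15 min |
| Friday's | 2.0 mM | 5.00 mM |  | 15 min |

- south-west (time / min: Qf / %, Qd / %, Qa / %): 1.50: 27.8, 0, 60.2; 3.00: 26.3, 0, 60.9; 5.00: 25.0, 0.1, 62.0; 6.00: 26.5, 0, 59.9; 8.00: 26.6, 0, 59.4; 10.0: 26.8, 0.6, 62.1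
- south-east (time / min: Qf / %, Qd / %, Qa / %): 0.500: 100.9, 1.7, 0.7; 1.50: 102.0, 0.6, 0; 3.00: 99.6, 0.3, 0; 5.00: 99.8, 1.4, 1.7; 6.00: 99.7, 0, 0.3; 8.00: 101.0, 1.3, 0.5; 10.0: 99.7, 0, 0

(each reading ± 1 percentage point)

* final Qf, as a percentage of the Qa charged, for each flask in turn (Thursday's, Monday's, Friday's)



Climb the ladder in decades of time. On the lowest rung, the south-east run with 7.6 mM Qb reads 0.7% Qa at 0.500 min. On the next, the south-west run with 1.3 mM Qb has stopped by 1.50 min, 0.477 decade higher. Thursday's holds the least Qb; if the rate follows [Qb], it loses 0.114 decade against the south-west run, less than the decade in hand. On the top rung, then, the flask waits, and the count of Qb remains to be done.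

Average the south-west plateau: Qa 60.7%, Qf 26.5%, Qd 0.117%. Call the Qa standing in none of these read forms the parked share, 12.6%, a reading with a scatter of 1 percentage point per reading. Give each parked Qa one Qb and each Qf two: that comes to an amount of Qb equal to 65.6% of the Qa charged, beside the 65.0% actually charged in the south-west run, so Qb is the limiting reagent there. With Qb limiting and the parked share held fixed, Qf is half of the difference between [Qb]/[Qa] as charged and the parked share. Thursday's gets 18.7% and Monday's 33.7%. Friday's charges 2.50 Qb per Qa, more than Qf takes, so expect the ceiling, 100%.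

The forecast gives 18.5%, 34% and 100%, holding that “the unseen material looks like a mono-level species carrying one Qb”. The flasks give 19.5%, 35.0% and 99.3%.

    Qa + Qb ⇌ Qd + Qc (K = 0.860, k = 329 M⁻¹ s⁻¹)
    Qa + Qb → Qe + Qc (k = 85.5 M⁻¹ s⁻¹)
    Qb + Qd → Qf + Qc (k = 581 M⁻¹ s⁻¹)
    Qb + Qe → Qf + Qc (k = 519 M⁻¹ s⁻¹)
    Qa + Qd → Qg (k = 12.8 M⁻¹ s⁻¹)

On Monday's, Qa 53.2%, Qf 35.0% and Qd 0% leave a parked share of 11.8%, close to the south-west reading; it stands as Qe 8.32% and Qg 3.48%, each Qg counting two because it holds two Qa. Take Monday's with half the Qa: the rule gives 73.7% Qf, and the flask gives 77.9%. Set Monday's half-life of Qd by Qa + Qd → Qg alone, with Qa as charged, 0.45 min, beside 15 min: it lies 1.52 decades lower. Monday's Qd stands at 0% while Qe stands at 8.32%.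

(All runs are calculated for substances that don't exist, and the scatter is random.)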